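## Retrosynthetic overview

- Last skeletal bond: the ester C–O, between MOM-protected (2R,3R)-secoisolariciresinol and MOM-protected (E)-ferulic acid. The diol is C2-symmetric, so both CH2OH groups are equivalent; global MOM removal finishes the synthesis.
- The diol comes from LiAlH4 opening of a trans-(3R,4R)-dibenzylbutyrolactone, itself made by alkylating an (R)-β-arylmethyl-γ-butyrolactone enolate with a benzylic bromide. The three aryl fragments (lactone, benzyl bromide, cinnamic acid; 14–19 heavy atoms each) are joined in these two late couplings.
- The (R)-lactone comes from Cu-catalysed aryl Grignard opening of a cyclopropane-fused lactone built from (R)-epichlorohydrin and dimethyl malonate. This is the only source of chirality.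
- All three aryl units come from one aryl bromide: catechol, O-methylation, para-bromination, MOM protection.
- Ring order: the arenes are bought intact. The cyclopropane and γ-lactone form together (step 5), the cyclopropane is opened (step 6) and the lactone is opened (step 11). No ring is formed afterwards.

Assumption: a Grignard reagent made and consumed in the same flask counts as part of that step, and (R)-epichlorohydrin is bought enantiopure.

## Route

**Step 1**
Reactants: 1 catechol
Product: 2 guaiacol (2-methoxyphenol)
Conditions: MeI (0.9 equiv), K2CO3, acetone, reflux; wash out excess catechol with water, extract 2 into aq NaOH away from veratrole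
Reagents that add atoms: iodomethane, CI
Why: Williamson ether synthesis; with catechol in excess the mono-ether dominates and is separated by its acidity.

**Step 2**
Reactants: 2 guaiacol
Product: 3 4-bromo-2-methoxyphenol
Conditions: Bu4NBr3 (1.0 equiv), CH2Cl2/MeOH, rt
Reagents that add atoms: tetrabutylammonium tribromide (written as the Bu4N+ Br−·Br2 salt), CCCC[N+](CCCC)(CCCC)CCCC.[Br-].BrBr
Why: Electrophilic aromatic bromination; the free OH is the strongest director and the bulky tribromide favours para over ortho, so substitution goes para to OH and meta to OMe.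

**Step 3**
Reactants: 3 4-bromo-2-methoxyphenol
Product: 4 4-bromo-2-methoxy-1-(methoxymethoxy)benzene
Conditions: MOMCl, i-Pr2NEt, CH2Cl2, 0 °C to rt
Reagents that add atoms: chloromethyl methyl ether, COCCl
Why: Phenol O-alkylation (MOM protection); the acetal survives Grignard, enolate, hydride and Pd chemistry and comes off with mild acid.

**Step 4**
Reactants: 5 malonic acid
Product: 6 dimethyl malonate
Conditions: MeOH, cat. H2SO4, reflux
Reagents that add atoms: methanol, CO
Why: Fischer esterification driven by excess methanol.

**Step 5**
Reactants: 6 dimethyl malonate; 7 (R)-epichlorohydrin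
Product: 8 methyl (1S,5R)-2-oxo-3-oxabicyclo[3.1.0]hexane-1-carboxylate
Conditions: NaOMe, MeOH, reflux, 18 h
Reagents that add atoms: none
Why: Malonate–epichlorohydrin annulation (epoxide opening, epoxide re-closure, 3-exo-tet cyclopropanation with inversion, lactonisation); the epichlorohydrin stereocentre becomes C5 (R) and the cis ring fusion fixes C1 (S).

**Step 6**
Reactants: 4 aryl bromide (1.5 equiv, as its Grignard); 8 cyclopropane lactone
Product: 9 methyl (4R)-4-[3-methoxy-4-(methoxymethoxy)benzyl]-2-oxotetrahydrofuran-3-carboxylate (C3 epimer mixture, mainly trans)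
Conditions: 4, Mg, THF, 45 °C; then CuI (15 mol%), 8, THF, −40 to −15 °C; aq NH4Cl
Reagents that add atoms: none
Why: Cu-catalysed homoconjugate (SN2-type) opening of the doubly activated cyclopropane at its CH2; C5 of 8 is untouched and becomes the (4R) centre.

**Step 7**
Reactants: 9 lactone ester
Product: 10 (4R)-4-[3-methoxy-4-(methoxymethoxy)benzyl]dihydrofuran-2(3H)-one
Conditions: LiCl, DMSO, H2O (2 equiv), 140 °C
Reagents that add atoms: none
Why: Krapcho demethoxycarbonylation of the malonate-type ester under neutral conditions; C4 is not epimerisable and the MOM ether is stable.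

**Step 8**
Reactants: 4 aryl bromide
Product: 11 [3-methoxy-4-(methoxymethoxy)phenyl]methanol
Conditions: Mg, THF, 45 °C; then dry (CH2O)n, 0 °C to 50 °C; aq NH4Cl
Reagents that add atoms: formaldehyde (as paraformaldehyde), C=O
Why: Grignard addition to formaldehyde gives the one-carbon-homologated benzylic alcohol directly.

**Step 9**
Reactants: 11 benzylic alcohol
Product: 12 4-(bromomethyl)-2-methoxy-1-(methoxymethoxy)benzene (used at once)
Conditions: CBr4, PPh3, CH2Cl2, 0 °C
Reagents that add atoms: carbon tetrabromide, BrC(Br)(Br)Br
Why: Appel bromination is essentially neutral, so the acid-labile MOM acetal survives.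

**Step 10**
Reactants: 10 (R)-lactone; 12 benzylic bromide (1.2 equiv)
Product: 13 (3R,4R)-3,4-bis[3-methoxy-4-(methoxymethoxy)benzyl]dihydrofuran-2(3H)-one (trans)
Conditions: LiHMDS (1.1 equiv), THF, −78 °C; then 12, DMPU, −78 to −40 °C
Reagents that add atoms: none
Why: Lactone enolate alkylation; the bromide approaches anti to the C4 benzyl group, setting C3 as R (trans, typically ≥95:5).

**Step 11**
Reactants: 13 trans-lactone
Product: 14 (2R,3R)-2,3-bis[3-methoxy-4-(methoxymethoxy)benzyl]butane-1,4-diol
Conditions: LiAlH4, THF, 0 °C to rt; Fieser (basic) work-up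
Reagents that add atoms: none
Why: Hydride reduction of the lactone to the 1,4-diol; neither stereocentre is touched and the basic work-up keeps the MOM ethers.

**Step 12**
Reactants: 4 aryl bromide; 15 acrylic acid (1.5 equiv)
Product: 16 (E)-3-[3-methoxy-4-(methoxymethoxy)phenyl]prop-2-enoic acid
Conditions: Pd(OAc)2 (2 mol%), P(o-tol)3 (6 mol%), Et3N (3 equiv), DMF, 100 °C; acidify to pH 4 (citric acid, 0 °C)
Reagents that add atoms: none
Why: Mizoroki–Heck arylation of acrylic acid; syn-insertion and syn-β-hydride elimination give the E-cinnamic acid.

**Step 13**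
Reactants: 14 diol (2.0 equiv, excess recovered); 16 acid (1.0 equiv)
Product: 17 (2R,3R)-4-hydroxy-2,3-bis[3-methoxy-4-(methoxymethoxy)benzyl]butyl (E)-3-[3-methoxy-4-(methoxymethoxy)phenyl]prop-2-enoate
Conditions: EDC·HCl, DMAP (0.2 equiv), CH2Cl2, 0 °C to rt
Reagents that add atoms: none
Why: Steglich esterification; the C2 symmetry means either hydroxyl gives the same mono-ester, and excess diol suppresses the diester.

**Step 14**
Reactants: 17 tris-MOM ester
Product: 18 hanultarin
Conditions: 2 M aq HCl, THF/i-PrOH (1:1), 40 °C; NaHCO3 work-up
Reagents that add atoms: none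
Why: Acid-catalysed hydrolysis of the three aryl MOM acetals; the conditions are too mild to cleave the cinnamate, i-PrOH traps formaldehyde, and any acyl shift between the two equivalent hydroxyls is degenerate.

## Compound list

1 | catechol (benzene-1,2-diol) | Oc1ccccc1O | starting material
2 | guaiacol (2-methoxyphenol) | COc1ccccc1O | intermediate
3 | 4-bromo-2-methoxyphenol | COc1cc(Br)ccc1O | intermediate
4 | 4-bromo-2-methoxy-1-(methoxymethoxy)benzene | COCOc1ccc(Br)cc1OC | intermediate
5 | malonic acid | OC(=O)CC(=O)O | starting material
6 | dimethyl malonate | COC(=O)CC(=O)OC | intermediate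
7 | (R)-epichlorohydrin, (2R)-2-(chloromethyl)oxirane | ClC[C@H]1CO1 | starting material
8 | methyl (1S,5R)-2-oxo-3-oxabicyclo[3.1.0]hexane-1-carboxylate | COC(=O)[C@]12C[C@H]1COC2=O | intermediate
9 | methyl (4R)-4-[3-methoxy-4-(methoxymethoxy)benzyl]-2-oxotetrahydrofuran-3-carboxylate (C3 epimers) | COC(=O)C1[C@@H](Cc2ccc(OCOC)c(OC)c2)COC1=O | intermediate
10 | (4R)-4-[3-methoxy-4-(methoxymethoxy)benzyl]dihydrofuran-2(3H)-one | COCOc1ccc(C[C@H]2COC(=O)C2)cc1OC | intermediate
11 | [3-methoxy-4-(methoxymethoxy)phenyl]methanol | COCOc1ccc(CO)cc1OC | intermediate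
12 | 4-(bromomethyl)-2-methoxy-1-(methoxymethoxy)benzene | COCOc1ccc(CBr)cc1OC | intermediate
13 | (3R,4R)-3,4-bis[3-methoxy-4-(methoxymethoxy)benzyl]dihydrofuran-2(3H)-one | COCOc1ccc(C[C@H]2COC(=O)[C@@H]2Cc3ccc(OCOC)c(OC)c3)cc1OC | intermediate
14 | (2R,3R)-2,3-bis[3-methoxy-4-(methoxymethoxy)benzyl]butane-1,4-diol | OC[C@H](Cc1ccc(OCOC)c(OC)c1)[C@H](CO)Cc1ccc(OCOC)c(OC)c1 | intermediate
15 | acrylic acid | C=CC(=O)O | starting material
16 | (E)-3-[3-methoxy-4-(methoxymethoxy)phenyl]prop-2-enoic acid | COCOc1ccc(/C=C/C(=O)O)cc1OC | intermediate
17 | (2R,3R)-4-hydroxy-2,3-bis[3-methoxy-4-(methoxymethoxy)benzyl]butyl (E)-3-[3-methoxy-4-(methoxymethoxy)phenyl]prop-2-enoate | COCOc1ccc(/C=C/C(=O)OC[C@H](Cc2ccc(OCOC)c(OC)c2)[C@H](CO)Cc2ccc(OCOC)c(OC)c2)cc1OC | intermediate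
18 | hanultarin | COc1cc(/C=C/C(=O)OC[C@H](Cc2ccc(O)c(OC)c2)[C@H](CO)Cc2ccc(O)c(OC)c2)ccc1O | target

## Summary

Total step count: 14.

Longest linear sequence: 9 steps (1→2→3→4→9→10→13→14→17→18, i.e. steps 1, 2, 3, 6, 7, 10, 11, 13, 14; the path through 11 and 12 is also 9).

Enantiopurity: step 5 usually gives slightly less than full ee because a minor pathway (direct chloride displacement) leads to the enantiomer. If needed, upgrade by recrystallising 13 or 14.

Steps most likely to fail:

1. **Step 6, aryl Grignard/CuI opening of the cyclopropane lactone.** Aryl cuprates are less reactive than alkyl ones and 1,2-addition to the carbonyls can compete. Fallback: make lactone 10 by a different route. Formylate 4 (Mg, then DMF), run a Stobbe condensation with dimethyl succinate, hydrogenate the itaconate half-ester with a chiral Rh-bisphosphine catalyst, then reduce the ester selectively (Ca(BH4)2) and lactonise.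

2. **Step 13, mono-esterification of the symmetric diol.** Diester formation is possible and the excess diol must be recycled. Fallback: differentiate the two oxygens through lactone 13. Open it to the hydroxy Weinreb amide (Me2AlN(OMe)Me), protect the alcohol as its TBS ether, reduce the amide to the primary alcohol (LiAlH4 to the aldehyde, then NaBH4 at once to limit α-epimerisation), and acylate that single free OH with excess 16. The final acid step then removes TBS and MOM together.

3. **Step 14, acidic removal of three MOM groups beside the cinnamate ester.** Risks are partial ester solvolysis and formaldehyde alkylation of the free guaiacyl rings. Fallback: change the protecting-group strategy to fluoride-labile TIPS ethers (TIPSCl/imidazole in step 3, carried through the same sequence), so the last step is buffered TBAF/AcOH in THF at 0 °C with no strong acid present.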